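**Retrosynthetic overview**
1. Target 11 ⇐ 3-O-benzoate 10 by mild methanolysis; 10 ⇐ 5,7-diol 9 by selective 7-O-prenylation, so the acid- and hydrogenation-sensitive prenyl ether goes on late.
2. 9 ⇐ 5,7-di-O-benzyl flavonol 7 by 3-O-benzoylation, then hydrogenolysis.
3. Pyranone ring of 7 (the only ring formed; both benzene rings are bought) ⇐ Algar–Flynn–Oyamada oxidative cyclisation of 2'-hydroxychalcone 5.
4. Key C–C bond (C2–C3 of the flavonol) ⇐ intermolecular Claisen–Schmidt aldol condensation of acetophenone 2 with 4-methoxybenzaldehyde 3.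
5. 2 ⇐ phloroacetophenone 1 by selective 2,4-di-O-benzylation.

Assumption: the target has no stereocentre and no E/Z-defined alkene, so it is achiral and "single enantiomer" requires no stereocontrol; the compound as drawn is made.

**Route**

Step 1
Reactants: 1 1-(2,4,6-trihydroxyphenyl)ethan-1-one (phloroacetophenone, dried)
Product: 2 1-[2,4-bis(benzyloxy)-6-hydroxyphenyl]ethan-1-one
Conditions: BnBr (2.1 equiv), K2CO3 (2.5 equiv), DMF, rt to 40 °C
Reagents that add atoms: benzyl bromide, BrCc1ccccc1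
Why: Williamson ether synthesis in which the 4-OH and one ortho OH are alkylated while the last ortho OH, locked in a hydrogen bond to the ketone, stays free under mild base and limited BnBr.

Step 2
Reactants: 2 1-[2,4-bis(benzyloxy)-6-hydroxyphenyl]ethan-1-one; 3 4-methoxybenzaldehyde (1.3 equiv)
Product: 5 chalcone (E)-1-[2,4-bis(benzyloxy)-6-hydroxyphenyl]-3-(4-methoxyphenyl)prop-2-en-1-one, via β-hydroxy ketone aldol adduct 4 (not isolated)
Conditions: KOH (50% aq, excess), EtOH/THF, rt, 24–48 h; then cold dilute HCl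
Reagents that add atoms: none
Why: Claisen–Schmidt crossed aldol condensation in which the methyl ketone enolate adds to the non-enolisable aldehyde and E1cB dehydration gives the conjugated, thermodynamically favoured E-enone.

Step 3
Reactants: 5 chalcone (E)-1-[2,4-bis(benzyloxy)-6-hydroxyphenyl]-3-(4-methoxyphenyl)prop-2-en-1-one
Product: 7 flavonol 5,7-bis(benzyloxy)-3-hydroxy-2-(4-methoxyphenyl)-4H-chromen-4-one, via trans-dihydroflavonol 6 (not isolated)
Conditions: 30% H2O2 (5 equiv), aq NaOH, MeOH/THF, 0 °C to rt; then dilute HCl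
Reagents that add atoms: hydrogen peroxide, OO
Why: Algar–Flynn–Oyamada reaction in which alkaline peroxide oxygenates the enone α-carbon as the 2'-phenoxide closes the six-membered ring at the β-carbon (favoured by the 4-methoxyphenyl group), and the racemic trans-3-hydroxyflavanone is dehydrogenated in the same medium to the achiral flavonol.

Step 4
Reactants: 7 flavonol 5,7-bis(benzyloxy)-3-hydroxy-2-(4-methoxyphenyl)-4H-chromen-4-one
Product: 8 5,7-bis(benzyloxy)-2-(4-methoxyphenyl)-4-oxo-4H-chromen-3-yl benzoate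
Conditions: BzCl (1.3 equiv), Et3N (2 equiv), DMAP (cat.), CH2Cl2, 0 °C to rt
Reagents that add atoms: benzoyl chloride, O=C(Cl)c1ccccc1
Why: DMAP-catalysed O-acylation of the only free hydroxyl masks the 3-OH so that it cannot compete in the later alkylation.

Step 5
Reactants: 8 5,7-bis(benzyloxy)-2-(4-methoxyphenyl)-4-oxo-4H-chromen-3-yl benzoate
Product: 9 5,7-dihydroxy-2-(4-methoxyphenyl)-4-oxo-4H-chromen-3-yl benzoate
Conditions: H2 (1 atm), 10% Pd/C, THF/EtOAc, rt, stopped after uptake of 2 equiv H2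
Reagents that add atoms: none
Why: Catalytic hydrogenolysis cleaves both benzyl aryl ethers under neutral conditions that leave the tetrasubstituted chromone double bond, the aryl methyl ether and the benzoate intact.

Step 6
Reactants: 9 5,7-dihydroxy-2-(4-methoxyphenyl)-4-oxo-4H-chromen-3-yl benzoate
Product: 10 5-hydroxy-2-(4-methoxyphenyl)-7-[(3-methylbut-2-en-1-yl)oxy]-4-oxo-4H-chromen-3-yl benzoate
Conditions: prenyl bromide (1.1 equiv), K2CO3 (1.2 equiv), dry acetone, rt to 40 °C
Reagents that add atoms: prenyl bromide (1-bromo-3-methylbut-2-ene), CC(C)=CCBr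
Why: Williamson etherification (SN2 at the primary allylic carbon) occurs only at the acidic 7-OH because the 5-OH is held in a chelate with the C4 carbonyl and the 3-O is blocked, and the mild temperature avoids Claisen rearrangement.

Step 7
Reactants: 10 5-hydroxy-2-(4-methoxyphenyl)-7-[(3-methylbut-2-en-1-yl)oxy]-4-oxo-4H-chromen-3-yl benzoate
Product: 11 3,5-dihydroxy-2-(4-methoxyphenyl)-7-[(3-methylbut-2-en-1-yl)oxy]-4H-chromen-4-one
Conditions: K2CO3 (0.5 equiv), dry MeOH/THF, N2, rt; then aq NH4Cl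
Reagents that add atoms: none
Why: Base-mediated transesterification (methanolysis) of the activated enol benzoate frees the 3-OH under non-acidic, non-reductive conditions that the prenyl ether tolerates.

**Compound list**
1 | 1-(2,4,6-trihydroxyphenyl)ethan-1-one (phloroacetophenone) | CC(=O)c1c(O)cc(O)cc1O | starting material
2 | 1-[2,4-bis(benzyloxy)-6-hydroxyphenyl]ethan-1-one | CC(=O)c1c(O)cc(OCc2ccccc2)cc1OCc1ccccc1 | intermediate
3 | 4-methoxybenzaldehyde | COc1ccc(C=O)cc1 | starting material
4 | 1-[2,4-bis(benzyloxy)-6-hydroxyphenyl]-3-hydroxy-3-(4-methoxyphenyl)propan-1-one (racemic aldol adduct, stereocentre not controlled, not isolated) | COc1ccc(C(O)CC(=O)c2c(O)cc(OCc3ccccc3)cc2OCc2ccccc2)cc1 | intermediate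
5 | (E)-1-[2,4-bis(benzyloxy)-6-hydroxyphenyl]-3-(4-methoxyphenyl)prop-2-en-1-one | COc1ccc(/C=C/C(=O)c2c(O)cc(OCc3ccccc3)cc2OCc2ccccc2)cc1 | intermediate
6 | trans-5,7-bis(benzyloxy)-3-hydroxy-2-(4-methoxyphenyl)chroman-4-one (racemic; 2R,3R enantiomer drawn; not isolated) | O=C1c2c(OCc3ccccc3)cc(OCc3ccccc3)cc2O[C@H](c2ccc(OC)cc2)[C@H]1O | intermediate
7 | 5,7-bis(benzyloxy)-3-hydroxy-2-(4-methoxyphenyl)-4H-chromen-4-one | COc1ccc(-c2oc3cc(OCc4ccccc4)cc(OCc4ccccc4)c3c(=O)c2O)cc1 | intermediate
8 | 5,7-bis(benzyloxy)-2-(4-methoxyphenyl)-4-oxo-4H-chromen-3-yl benzoate | COc1ccc(-c2oc3cc(OCc4ccccc4)cc(OCc4ccccc4)c3c(=O)c2OC(=O)c2ccccc2)cc1 | intermediate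
9 | 5,7-dihydroxy-2-(4-methoxyphenyl)-4-oxo-4H-chromen-3-yl benzoate | COc1ccc(-c2oc3cc(O)cc(O)c3c(=O)c2OC(=O)c2ccccc2)cc1 | intermediate
10 | 5-hydroxy-2-(4-methoxyphenyl)-7-[(3-methylbut-2-en-1-yl)oxy]-4-oxo-4H-chromen-3-yl benzoate | COc1ccc(-c2oc3cc(OCC=C(C)C)cc(O)c3c(=O)c2OC(=O)c2ccccc2)cc1 | intermediate
11 | 3,5-dihydroxy-2-(4-methoxyphenyl)-7-[(3-methylbut-2-en-1-yl)oxy]-4H-chromen-4-one (CNP0163238.0) | COc1ccc(-c2oc3cc(OCC=C(C)C)cc(O)c3c(=O)c2O)cc1 | target

**Totals**
Total step count: 7. Longest linear sequence: 7 steps (1 → 11; aldehyde 3 is bought and enters at step 2).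

**Steps most likely to fail, with fallbacks**

Step 3 (Algar–Flynn–Oyamada). A 6'-alkoxy group on the chalcone can divert part of the material to the aurone or leave the dihydroflavonol unoxidised. The fallback sets out from chalcone 5. Oxidative cyclisation with catalytic I2 in DMSO at 120–130 °C gives the flavone 5,7-bis(benzyloxy)-2-(4-methoxyphenyl)-4H-chromen-4-one F1. Epoxidation of its C2=C3 bond with dimethyldioxirane in acetone/CH2Cl2 at 0 °C (short contact time to spare the benzyl ethers) gives the racemic cis-fused flavone 2,3-epoxide 5,7-bis(benzyloxy)-2,3-epoxy-2-(4-methoxyphenyl)chroman-4-one F2. Catalytic p-TsOH then opens and tautomerises F2 to flavonol 7, where the route is rejoined.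

Step 1 (selective di-O-benzylation). Over-benzylation and C-benzylation of the electron-rich ring can lower the yield of 2. The fallback sets out from 1. Exhaustive O-benzylation (BnBr 3.5–4 equiv, K2CO3, DMF, 70 °C) gives 1-[2,4,6-tris(benzyloxy)phenyl]ethan-1-one F3. Chelation-controlled removal of one benzyl group ortho to the ketone with MgBr2·OEt2 in toluene/Et2O at reflux then returns 2.

Step 6 (7-O-prenylation). Base could cause some benzoyl transfer, C-alkylation or over-alkylation. The fallback sets out from 9 and uses a Mitsunobu etherification with 3-methylbut-2-en-1-ol, PPh3 and DIAD in THF at 0 °C. No base is present, and the most acidic phenol (7-OH) reacts, so the route is rejoined at 10. This fallback makes no new compound (entry F0).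

**Further compounds**
F1 | step 3 | 5,7-bis(benzyloxy)-2-(4-methoxyphenyl)-4H-chromen-4-one | COc1ccc(-c2cc(=O)c3c(OCc4ccccc4)cc(OCc4ccccc4)cc3o2)cc1
F2 | step 3 | 5,7-bis(benzyloxy)-2,3-epoxy-2-(4-methoxyphenyl)chroman-4-one (racemic, cis-fused; one enantiomer drawn) | O=C1[C@@H]2O[C@]2(c2ccc(OC)cc2)Oc2cc(OCc3ccccc3)cc(OCc3ccccc3)c12
F3 | step 1 | 1-[2,4,6-tris(benzyloxy)phenyl]ethan-1-one | CC(=O)c1c(OCc2ccccc2)cc(OCc2ccccc2)cc1OCc1ccccc1
F0 | step 6 | none | none
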